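**Plan**

- Retrosynthetic cuts: the C1 ester; both aldehydes (back to an 11,12-diol, with the C12 oxygen from allylic oxidation of a C8 methyl and C9–C11 from a [2,3] shift off a 7β-oxygen); then ring A at C2–C3 and C4–C5; ring B goes back to an arene.
- Forward order: ring B first, by dearomatising 2-methoxy-5-methylbenzoic acid (asymmetric Birch reduction–methylation). Ring A second, by a one-flask formal [4+2] annulation of a ring-B ketal/silyl enol ether with the enol silane of isobutyraldehyde. Then C11 and C12 are added to ring B; the ester and the dial come last.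
- Enabling feature: in ring A the oxygens on C1 and C5 stand 1,3 across the quaternary C10. One fragment can therefore hold an oxocarbenium carbon (C5) and an enol carbon (C2), which take up the two ends of the C3–C4 unit carrying the gem-dimethyl group.
- Stereochemistry: C10 from the prolinol-ether auxiliary; C5 from attack anti to the C10 side arm in the annulation; C1 and C7 from hydride delivery by the 5α-hydroxyl; C9 from suprafacial [2,3] transfer from the 7β-oxygen.

Key step: step 6

Remark on names: bicyclic compounds carry drimane numbering (decalin C1–C10; C11 on C9, C12 on C8, C13 and C14 on C4, C15 on C10, the C10 methyl β); "11-nor" means C11 is still missing.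

Assumption: methylation of enolate 4 from the (S)-auxiliary is taken to give the (1R) quaternary carbon of 5 (electrophile anti to the methoxymethyl arm of the chelated enolate). Should this auxiliary deliver the other sense, its commercial (R)-enantiomer is used and all compounds from 6 on stay as drawn.

**Route**

Step 1
Reactants: 1 2-methoxy-5-methylbenzoic acid; 2 (S)-2-(methoxymethyl)pyrrolidine
Product: 3 [(2S)-2-(methoxymethyl)pyrrolidin-1-yl](2-methoxy-5-methylphenyl)methanone
Conditions: DCC, HOBt (cat.), CH2Cl2, 0 °C to rt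
Reagents that add atoms: none
Why: Carbodiimide amide coupling of an aryl acid with a secondary amine is routine and attaches the chiral auxiliary; no stereocentre is formed.

Step 2
Reactants: 3 [(2S)-2-(methoxymethyl)pyrrolidin-1-yl](2-methoxy-5-methylphenyl)methanone
Product: 5 [(2S)-2-(methoxymethyl)pyrrolidin-1-yl][(1R)-2-methoxy-1,5-dimethylcyclohexa-2,5-dien-1-yl]methanone, via potassium enolate 4 (not isolated)
Conditions: K (2.2 equiv), NH3(l)/THF, t-BuOH (1 equiv), −78 °C; then MeI, −78 °C
Reagents that add atoms: iodomethane, CI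
Why: Birch reduction of the benzamide ring gives the amide enolate 4 (sp3 carbon para to the carbonyl), and methylation of this chelated chiral enolate anti to the methoxymethyl arm (asymmetric Birch reduction–alkylation) should set the quaternary carbon that becomes C10.

Step 3
Reactants: 5 [(2S)-2-(methoxymethyl)pyrrolidin-1-yl][(1R)-2-methoxy-1,5-dimethylcyclohexa-2,5-dien-1-yl]methanone
Product: 6 1-[(1R)-2-methoxy-1,5-dimethylcyclohexa-2,5-dien-1-yl]ethan-1-one
Conditions: MeLi (3 equiv), THF, −78 to 0 °C; then aq. NH4Cl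
Reagents that add atoms: methyllithium, [Li]C
Why: Organolithium addition to a tertiary amide stops at the tetrahedral lithium alkoxide, which collapses to the methyl ketone only on work-up and releases the auxiliary, while the enol ether and the skipped diene are untouched.

Step 4
Reactants: 6 1-[(1R)-2-methoxy-1,5-dimethylcyclohexa-2,5-dien-1-yl]ethan-1-one
Product: 7 1-[(1S)-6,6-bis(benzyloxy)-1,3-dimethylcyclohex-2-en-1-yl]ethan-1-one
Conditions: BnOH (10 equiv), PPTS (5 mol %), 4 Å MS, toluene, 40 °C, reduced pressure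
Reagents that add atoms: benzyl alcohol, OCc1ccccc1
Why: Acid-catalysed addition of benzyl alcohol to the enol ether followed by ketal exchange (methanol removed) turns C5 into a dibenzyl ketal, the later oxocarbenium source whose remaining benzyl group can be cleaved from a tertiary oxygen; the hindered acetyl group should not ketalise (the descriptor changes only through the priority rules).

Step 5
Reactants: 7 1-[(1S)-6,6-bis(benzyloxy)-1,3-dimethylcyclohex-2-en-1-yl]ethan-1-one
Product: 8 tert-butyl({1-[(1S)-6,6-bis(benzyloxy)-1,3-dimethylcyclohex-2-en-1-yl]ethenyl}oxy)dimethylsilane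
Conditions: LiN(i-Pr)2 (LDA), THF, −78 °C; then TBSCl, DMPU, −78 to 0 °C
Reagents that add atoms: tert-butyl(chloro)dimethylsilane, CC(C)(C)[Si](C)(C)Cl
Why: The acetyl methyl is the only enolisable position, so deprotonation and O-silylation (silyl enol ether formation) should give a single terminal enol silane.

Step 6
Reactants: 8 tert-butyl({1-[(1S)-6,6-bis(benzyloxy)-1,3-dimethylcyclohex-2-en-1-yl]ethenyl}oxy)dimethylsilane; 9 2-methyl-1-(trimethylsilyloxy)prop-1-ene
Product: 13 5α-benzyloxy-11-nordrima-2,8-dien-1-one, via oxocarbenium triflate 10 (not isolated), via silyloxycarbenium triflate 11 (not isolated), via silyloxy ketone 12 (not isolated)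
Conditions: 9 (5 equiv), TMSOTf (0.3 equiv), 2,6-di-tert-butyl-4-methylpyridine (0.4 equiv), CH2Cl2, −78 °C, slow addition of 8; then DBU (3 equiv), −78 °C to rt
Reagents that add atoms: none
Why: Proposed new method: TMSOTf ionises ketal 8 to the ring-B benzyloxycarbenium ion 10, enol silane 9 attacks it through its dimethyl-substituted carbon (C4–C5, Mukaiyama-type addition to a ketal) to give the silyloxycarbenium ion 11, and the pendant TBS enol ether then attacks C3 (C2–C3, intramolecular Mukaiyama aldol) to give 12, the TBS group leaving as the chain-carrying silyl triflate, before DBU eliminates silanol (E1cB) to enone 13. The closest known reaction types are the addition of enol silanes to ketals under silyl triflate catalysis and the Lewis-acid formal [4+2] annulation of 3-alkoxycyclobutanones (masked 1,4-zwitterions) with enol silanes; the open-chain ketal/enol-silane pair 8 is a new substrate class for the one-flask version. Ring A, the only ring closed, forms in a favoured 6-(enolendo)-exo-trig mode at the oxocarbenium carbon C3. C5 is the only lasting new stereocentre (C3 is lost in the elimination): ion 10 is nearly flat around C5 (C5 and C8=C9 are trigonal) and C10 carries a small methyl next to the bulky silyloxyvinyl arm, so 9 should enter anti to the arm (arm perpendicular, Felkin-type), which puts C4 cis to the C10 methyl and the oxygen trans to it, and the resulting trans-diequatorial pair arm/C4 can only close to the trans-fused ring system. The step needs intermolecular attack at C5 to beat loss of H6 (enol ether), self-reaction of the silyl enol ether of 8 and Prins attack by the C8=C9 alkene; excess 9 with slow addition of 8, a hindered pyridine base, −78 °C and the far higher nucleophilicity of enol silanes over the alkene should secure this.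

Step 7
Reactants: 13 5α-benzyloxy-11-nordrima-2,8-dien-1-one
Product: 14 5α-hydroxy-11-nordrim-8-en-1-one
Conditions: Li (6 equiv), NH3(l)/THF, −78 °C, 20 min; then isoprene, solid NH4Cl
Reagents that add atoms: none
Why: Dissolving-metal reduction saturates the enone C2=C3 through its lithium enolate and cleaves the benzyl ether to the tertiary alkoxide in the same operation, while the isolated trisubstituted C8=C9 alkene is inert.

Step 8
Reactants: 14 5α-hydroxy-11-nordrim-8-en-1-one
Product: 15 5α-hydroxy-11-nordrim-8-ene-1,7-dione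
Conditions: CrO3, 3,5-dimethylpyrazole, CH2Cl2, −20 °C
Reagents that add atoms: chromium trioxide, O=[Cr](=O)=O
Why: Allylic oxidation with the CrO3–3,5-dimethylpyrazole complex should go to C7, the only allylic methylene (C10 is quaternary and a ring CH2 is preferred over the C8 methyl), and give the C7 enone.

Step 9
Reactants: 15 5α-hydroxy-11-nordrim-8-ene-1,7-dione
Product: 16 11-nordrim-8-ene-1β,5α,7β-triol
Conditions: Me4NBH(OAc)3 (8 equiv), MeCN/AcOH (1:1), −30 to 0 °C
Reagents that add atoms: none
Why: Saksena–Evans reduction: the C5 hydroxyl binds the triacetoxyborohydride and delivers hydride intramolecularly to the α face of both carbonyls that stand 1,3 to it (C1, and C7 by 1,2-addition to the enone), which should set 1β-OH and 7β-OH, each anti to the 5α-OH.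

Step 10
Reactants: 16 11-nordrim-8-ene-1β,5α,7β-triol
Product: 17 7β-[(tributylstannyl)methoxy]-11-nordrim-8-ene-1β,5α-diol
Conditions: KH (1.1 equiv), THF, 0 °C; then Bu3SnCH2I (1.1 equiv), 0 °C to rt
Reagents that add atoms: tributyl(iodomethyl)stannane, CCCC[Sn](CCCC)(CCCC)CI
Why: Williamson etherification of the least hindered alkoxide: the allylic C7 hydroxyl should react in preference to the neopentyl C1 hydroxyl and the tertiary C5 hydroxyl.

Step 11
Reactants: 17 7β-[(tributylstannyl)methoxy]-11-nordrim-8-ene-1β,5α-diol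
Product: 19 11-(triethylsilyloxy)drim-7-ene-1β,5α-diol, via trilithium alkoxide 18 (not isolated)
Conditions: n-BuLi (4 equiv), THF, −78 to −20 °C; then Et3SiCl (1.05 equiv), −78 °C; aq. NH4Cl
Reagents that add atoms: chlorotriethylsilane, CC[Si](CC)(CC)Cl
Why: Tin–lithium exchange gives the α-alkoxymethyllithium, which undergoes the Wittig–Still [2,3]-sigmatropic rearrangement suprafacially, so the hydroxymethyl carbon C11 arrives on the β face of C9 from the 7β-oxygen as the double bond moves to C7=C8, and the primary alkoxide of 18 is then silylated selectively in the flask.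

Step 12
Reactants: 20 (E)-3-(4-hydroxyphenyl)prop-2-enoic acid (p-coumaric acid)
Product: 22 (E)-3-[4-(tert-butyldimethylsilyloxy)phenyl]prop-2-enoic acid, via silyl ester 21 (not isolated)
Conditions: TBSCl (2.3 equiv), imidazole, DMF, rt; then AcOH/THF/H2O, rt
Reagents that add atoms: tert-butyl(chloro)dimethylsilane, CC(C)(C)[Si](C)(C)Cl
Why: Both acidic sites are silylated and the labile silyl ester is hydrolysed selectively by mild aqueous acid, leaving the aryl silyl ether (standard phenol protection).

Step 13
Reactants: 19 11-(triethylsilyloxy)drim-7-ene-1β,5α-diol; 22 (E)-3-[4-(tert-butyldimethylsilyloxy)phenyl]prop-2-enoic acid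
Product: 24 1β-{(E)-3-[4-(tert-butyldimethylsilyloxy)phenyl]prop-2-enoyloxy}-11-(triethylsilyloxy)drim-7-en-5α-ol, via mixed anhydride 23 (not isolated)
Conditions: 22 (1.5 equiv), 2,4,6-trichlorobenzoyl chloride, Et3N, THF, rt; then 19, DMAP, toluene, 60 °C
Reagents that add atoms: none
Why: Yamaguchi esterification through mixed anhydride 23 acylates the hindered equatorial C1 hydroxyl while the tertiary C5 hydroxyl does not react; no stereocentre is touched.

Step 14
Reactants: 24 1β-{(E)-3-[4-(tert-butyldimethylsilyloxy)phenyl]prop-2-enoyloxy}-11-(triethylsilyloxy)drim-7-en-5α-ol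
Product: 25 1β-{(E)-3-[4-(tert-butyldimethylsilyloxy)phenyl]prop-2-enoyloxy}-11-(triethylsilyloxy)drim-7-ene-5α,12-diol
Conditions: SeO2 (0.5 equiv), t-BuOOH (3 equiv), CH2Cl2, 0 °C to rt
Reagents that add atoms: tert-butyl hydroperoxide, CC(C)(C)OO (oxygen source, transferred by the SeO2 catalyst, O=[Se]=O)
Why: SeO2-catalysed allylic oxidation (ene reaction then [2,3] shift) of the trisubstituted C7=C8 alkene should occur at the methyl group on its more substituted end (C12, CH3 preferred over the C9 methine) and stop largely at the allylic alcohol, as in related drimenyl systems.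

Step 15
Reactants: 25 1β-{(E)-3-[4-(tert-butyldimethylsilyloxy)phenyl]prop-2-enoyloxy}-11-(triethylsilyloxy)drim-7-ene-5α,12-diol
Product: 26 1β-{(E)-3-[4-(tert-butyldimethylsilyloxy)phenyl]prop-2-enoyloxy}drim-7-ene-5α,11,12-triol
Conditions: PPTS (0.2 equiv), MeOH, 0 °C
Reagents that add atoms: none
Why: Mild acid methanolysis removes the primary triethylsilyl ether and leaves the acid-stable aryl silyl ether and the ester.

Step 16
Reactants: 26 1β-{(E)-3-[4-(tert-butyldimethylsilyloxy)phenyl]prop-2-enoyloxy}drim-7-ene-5α,11,12-triol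
Product: 27 1β-{(E)-3-[4-(tert-butyldimethylsilyloxy)phenyl]prop-2-enoyloxy}-5α-hydroxydrim-7-ene-11,12-dial
Conditions: (COCl)2, DMSO, CH2Cl2, −78 °C; then Et3N, −78 to −30 °C
Reagents that add atoms: none
Why: Swern oxidation activates both primary alcohols before base is added, so both should go to aldehydes without a lactol stage and, at low temperature, without epimerising C9; the tertiary alcohol and the protected phenol are inert.

Step 17
Reactants: 27 1β-{(E)-3-[4-(tert-butyldimethylsilyloxy)phenyl]prop-2-enoyloxy}-5α-hydroxydrim-7-ene-11,12-dial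
Product: 28 (1R,5R,9R,10S)-1β-[(E)-3-(4-hydroxyphenyl)prop-2-enoyloxy]-5α-hydroxydrim-7-ene-11,12-dial (target)
Conditions: HF·pyridine, pyridine, THF, 0 °C
Reagents that add atoms: none
Why: Buffered fluoride cleaves the aryl silyl ether under non-basic conditions that should spare the epimerisable, elimination-prone ene-dial.

**Compound list**

1 | 2-methoxy-5-methylbenzoic acid | Cc1ccc(OC)c(C(=O)O)c1 | starting material
2 | (S)-2-(methoxymethyl)pyrrolidine | COC[C@@H]1CCCN1 | starting material
3 | [(2S)-2-(methoxymethyl)pyrrolidin-1-yl](2-methoxy-5-methylphenyl)methanone | COC[C@@H]1CCCN1C(=O)c1cc(C)ccc1OC | intermediate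
4 | potassium enolate of the 1,4-dihydro amide | COC[C@@H]1CCCN1C([O-])=C1C=C(C)CC=C1OC.[K+] | intermediate
5 | [(2S)-2-(methoxymethyl)pyrrolidin-1-yl][(1R)-2-methoxy-1,5-dimethylcyclohexa-2,5-dien-1-yl]methanone | COC[C@@H]1CCCN1C(=O)[C@]1(C)C=C(C)CC=C1OC | intermediate
6 | 1-[(1R)-2-methoxy-1,5-dimethylcyclohexa-2,5-dien-1-yl]ethan-1-one | CC(=O)[C@]1(C)C=C(C)CC=C1OC | intermediate
7 | 1-[(1S)-6,6-bis(benzyloxy)-1,3-dimethylcyclohex-2-en-1-yl]ethan-1-one | CC(=O)[C@]1(C)C=C(C)CCC1(OCc1ccccc1)OCc1ccccc1 | intermediate
8 | tert-butyl({1-[(1S)-6,6-bis(benzyloxy)-1,3-dimethylcyclohex-2-en-1-yl]ethenyl}oxy)dimethylsilane | C=C(O[Si](C)(C)C(C)(C)C)[C@]1(C)C=C(C)CCC1(OCc1ccccc1)OCc1ccccc1 | intermediate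
9 | 2-methyl-1-(trimethylsilyloxy)prop-1-ene | CC(C)=CO[Si](C)(C)C | starting material
10 | ring-B benzyloxycarbenium triflate (C5 cation, C10 stereocentre intact) | C=C(O[Si](C)(C)C(C)(C)C)[C@]1(C)C=C(C)CCC1=[O+]Cc1ccccc1.[O-]S(=O)(=O)C(F)(F)F | intermediate
11 | C3 trimethylsilyloxycarbenium triflate (C4–C5 formed, benzyloxy trans to the C10 methyl) | C=C(O[Si](C)(C)C(C)(C)C)[C@]1(C)C=C(C)CC[C@@]1(OCc1ccccc1)C(C)(C)C=[O+][Si](C)(C)C.[O-]S(=O)(=O)C(F)(F)F | intermediate
12 | 5α-benzyloxy-3-(trimethylsilyloxy)-11-nordrim-8-en-1-one (both C3 epimers) | CC1(C)C(O[Si](C)(C)C)CC(=O)[C@]2(C)C=C(C)CC[C@@]12OCc1ccccc1 | intermediate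
13 | 5α-benzyloxy-11-nordrima-2,8-dien-1-one | CC1(C)C=CC(=O)[C@]2(C)C=C(C)CC[C@@]12OCc1ccccc1 | intermediate
14 | 5α-hydroxy-11-nordrim-8-en-1-one | CC1(C)CCC(=O)[C@]2(C)C=C(C)CC[C@@]12O | intermediate
15 | 5α-hydroxy-11-nordrim-8-ene-1,7-dione | CC1(C)CCC(=O)[C@]2(C)C=C(C)C(=O)C[C@@]12O | intermediate
16 | 11-nordrim-8-ene-1β,5α,7β-triol | CC1(C)CC[C@@H](O)[C@]2(C)C=C(C)[C@@H](O)C[C@@]12O | intermediate
17 | 7β-[(tributylstannyl)methoxy]-11-nordrim-8-ene-1β,5α-diol | CC1(C)CC[C@@H](O)[C@]2(C)C=C(C)[C@@H](OC[Sn](CCCC)(CCCC)CCCC)C[C@@]12O | intermediate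
18 | trilithium salt of drim-7-ene-1β,5α,11-triol (9α-H) | CC1(C)CC[C@@H]([O-])[C@]2(C)[C@@H](C[O-])C(C)=CC[C@@]12[O-].[Li+].[Li+].[Li+] | intermediate
19 | 11-(triethylsilyloxy)drim-7-ene-1β,5α-diol (9α-H) | CC1(C)CC[C@@H](O)[C@]2(C)[C@@H](CO[Si](CC)(CC)CC)C(C)=CC[C@@]12O | intermediate
20 | (E)-3-(4-hydroxyphenyl)prop-2-enoic acid | OC(=O)/C=C/c1ccc(O)cc1 | starting material
21 | tert-butyldimethylsilyl (E)-3-[4-(tert-butyldimethylsilyloxy)phenyl]prop-2-enoate | CC(C)(C)[Si](C)(C)OC(=O)/C=C/c1ccc(O[Si](C)(C)C(C)(C)C)cc1 | intermediate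
22 | (E)-3-[4-(tert-butyldimethylsilyloxy)phenyl]prop-2-enoic acid | OC(=O)/C=C/c1ccc(O[Si](C)(C)C(C)(C)C)cc1 | intermediate
23 | (E)-3-[4-(tert-butyldimethylsilyloxy)phenyl]prop-2-enoic 2,4,6-trichlorobenzoic anhydride | CC(C)(C)[Si](C)(C)Oc1ccc(/C=C/C(=O)OC(=O)c2c(Cl)cc(Cl)cc2Cl)cc1 | intermediate
24 | 1β-{(E)-3-[4-(tert-butyldimethylsilyloxy)phenyl]prop-2-enoyloxy}-11-(triethylsilyloxy)drim-7-en-5α-ol | CC1(C)CC[C@@H](OC(=O)/C=C/c2ccc(O[Si](C)(C)C(C)(C)C)cc2)[C@]2(C)[C@@H](CO[Si](CC)(CC)CC)C(C)=CC[C@@]12O | intermediate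
25 | 1β-{(E)-3-[4-(tert-butyldimethylsilyloxy)phenyl]prop-2-enoyloxy}-11-(triethylsilyloxy)drim-7-ene-5α,12-diol | CC1(C)CC[C@@H](OC(=O)/C=C/c2ccc(O[Si](C)(C)C(C)(C)C)cc2)[C@]2(C)[C@@H](CO[Si](CC)(CC)CC)C(CO)=CC[C@@]12O | intermediate
26 | 1β-{(E)-3-[4-(tert-butyldimethylsilyloxy)phenyl]prop-2-enoyloxy}drim-7-ene-5α,11,12-triol | CC1(C)CC[C@@H](OC(=O)/C=C/c2ccc(O[Si](C)(C)C(C)(C)C)cc2)[C@]2(C)[C@@H](CO)C(CO)=CC[C@@]12O | intermediate
27 | 1β-{(E)-3-[4-(tert-butyldimethylsilyloxy)phenyl]prop-2-enoyloxy}-5α-hydroxydrim-7-ene-11,12-dial | CC1(C)CC[C@@H](OC(=O)/C=C/c2ccc(O[Si](C)(C)C(C)(C)C)cc2)[C@]2(C)[C@@H](C=O)C(C=O)=CC[C@@]12O | intermediate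
28 | (1R,5R,9R,10S)-1β-[(E)-3-(4-hydroxyphenyl)prop-2-enoyloxy]-5α-hydroxydrim-7-ene-11,12-dial | CC1(C)CC[C@@H](OC(=O)/C=C/c2ccc(O)cc2)[C@]2(C)[C@@H](C=O)C(C=O)=CC[C@@]12O | target

**Count and risks**

Total step count: 17. Longest linear sequence: 16 steps (steps 1–11 and 13–17; step 12 makes acid 22 in a side branch).

Steps most likely to fail:

1. Step 6 (the labelled step). The intermolecular bond formation at the hindered oxocarbenium carbon may be too slow, so that proton loss to the benzyl enol ether or self-condensation of 8 takes over, or the nucleophile may enter from the wrong face. The fallback is stepwise and uses known chemistry. It sets out from 7, whose free acetyl group cannot self-condense. Addition of 9 to the ketal under TMSOTf catalysis (or with stoichiometric TiCl4) at −78 °C should give 2-[(1R,2R)-2-acetyl-1-(benzyloxy)-2,4-dimethylcyclohex-3-en-1-yl]-2-methylpropanal F1, which is isolated and freed from any C5 epimer. An intramolecular aldol condensation (KOH, MeOH, rt) then closes ring A, and the sequence comes back to the route at 13.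

2. Step 11. The α-alkoxymethyllithium may be protonated or undergo a [1,2]-shift before it rearranges, because the pseudo-equatorial 7β-ether reaches the [2,3] geometry only through a half-boat of ring B; incomplete selectivity in the etherification of step 10 feeds the same problem. The fallback sets out from 16 and needs no etherification. Heating with N,N-dimethylformamide dimethyl acetal (xylene, 150 °C) should bring about the thermal [2,3]-rearrangement of the allylic alcohol, the only hydroxyl that can rearrange, to 1β,5α-dihydroxy-N,N-dimethyldrim-7-en-11-amide F2. LiEt3BH reduces the amide to drim-7-ene-1β,5α,11-triol F3, and Et3SiCl with imidazole silylates the primary hydroxyl, which comes back to the route at 19.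

3. Step 3. The amide carbonyl is flanked by a quaternary carbon, so addition may stall and the organolithium may instead remove a doubly allylic ring proton. The fallback sets out from 5. LiH2NBH3 reduces the amide to [(1S)-2-methoxy-1,5-dimethylcyclohexa-2,5-dien-1-yl]methanol F4; Dess–Martin oxidation gives (1R)-2-methoxy-1,5-dimethylcyclohexa-2,5-diene-1-carbaldehyde F5; MeMgBr gives 1-[(1S)-2-methoxy-1,5-dimethylcyclohexa-2,5-dien-1-yl]ethan-1-ol F6 as both carbinol epimers; a second Dess–Martin oxidation comes back to the route at 6.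

**Further compounds**

F1 | step 6 | 2-[(1R,2R)-2-acetyl-1-(benzyloxy)-2,4-dimethylcyclohex-3-en-1-yl]-2-methylpropanal | CC(=O)[C@]1(C)C=C(C)CC[C@@]1(OCc1ccccc1)C(C)(C)C=O
F2 | step 11 | 1β,5α-dihydroxy-N,N-dimethyldrim-7-en-11-amide | CC1(C)CC[C@@H](O)[C@]2(C)[C@@H](C(=O)N(C)C)C(C)=CC[C@@]12O
F3 | step 11 | drim-7-ene-1β,5α,11-triol | CC1(C)CC[C@@H](O)[C@]2(C)[C@@H](CO)C(C)=CC[C@@]12O
F4 | step 3 | [(1S)-2-methoxy-1,5-dimethylcyclohexa-2,5-dien-1-yl]methanol | OC[C@]1(C)C=C(C)CC=C1OC
F5 | step 3 | (1R)-2-methoxy-1,5-dimethylcyclohexa-2,5-diene-1-carbaldehyde | O=C[C@]1(C)C=C(C)CC=C1OC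
F6 | step 3 | 1-[(1S)-2-methoxy-1,5-dimethylcyclohexa-2,5-dien-1-yl]ethan-1-ol | CC(O)[C@]1(C)C=C(C)CC=C1OC
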